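**Plan**
Numbering used: butenolide ring O1, C2 (C=O), C3, C4 (Br), C5; exocyclic C6 (H, Br); side-chain carbinol C1′.
Retrosynthesis: cut O1–C5 together with C6–Br (anti addition of a carboxylate oxygen and Br+ across a terminal C5≡C6 alkyne); acid back to aldehyde; the cis ene-yne-aldehyde back to a 2-furylcarbene, i.e. a 3-bromofuran-2-carbaldehyde tosylhydrazone; C6 back to DMF; C3–C1′ back to 3,4-dibromofuran plus a butanoyl unit.
Enabling feature: O1, C2, C3, C4 and C5 are the five atoms of a furan, and C3=C4 lies inside that ring. Opening the furan through its carbene therefore puts C2 and the C5≡C6 alkyne cis on the tetrasubstituted alkene, and the C5=C6 enol-lactone bond with Br anti to O1 is what 5-exo-dig bromolactonisation of that unit gives.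
Forward order: side chain onto the furan (steps 1–2), C6 added (step 3), acetate (step 4), furan opened to the chain (steps 5–6), oxidation (step 7), butenolide ring closed last (step 8).
Stereochemistry: C1′ (R) from Corey–Bakshi–Shibata reduction; the cis C2/C5 relation from the furan; the C5=C6 geometry from the anti stereospecificity of the ring closure.

Key step: step 8

Remark: the structure is read with the vinylic bromine on C6 on the side of C4, anti to the ring oxygen (the 5E isomer), and C1′ as R; the route is built for this isomer only.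

**Route**

Step 1
Reactants: 1 3,4-dibromofuran; 2 N-methoxy-N-methylbutanamide
Product: 4 1-(4-bromofuran-3-yl)butan-1-one, via 3-bromo-4-lithiofuran 3 (not isolated)
Conditions: n-BuLi (1.0 equiv), Et2O, −78 °C; then 2, −78 to −40 °C; aq. HCl
Reagents that add atoms: none
Why: Bromine–lithium exchange at one of the two equivalent C–Br bonds should give the 3-furyllithium, stable at −78 °C, and its acylation by the Weinreb amide stops at the ketone because the chelated tetrahedral adduct survives until the acidic work-up (halogen–metal exchange, then Weinreb ketone synthesis).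

Step 2
Reactants: 4 1-(4-bromofuran-3-yl)butan-1-one
Product: 5 (1R)-1-(4-bromofuran-3-yl)butan-1-ol
Conditions: (S)-1-methyl-3,3-diphenyltetrahydro-1H,3H-pyrrolo[1,2-c][1,3,2]oxazaborole (10 mol%), BH3·SMe2 (0.7 equiv), THF, −20 °C; MeOH
Reagents that add atoms: none
Why: Corey–Bakshi–Shibata reduction, in which the oxazaborolidine–borane complex binds the ketone anti to the larger 4-bromofuryl group and delivers hydride to the face that, as with aryl alkyl ketones and the (S)-catalyst, should give the (R)-carbinol and so sets C1′.

Step 3
Reactants: 5 (1R)-1-(4-bromofuran-3-yl)butan-1-ol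
Product: 7 3-bromo-4-[(1R)-1-hydroxybutyl]furan-2-carbaldehyde, via dilithio species 6 (not isolated)
Conditions: LiN(iPr)2 (2.3 equiv), THF, −78 °C; DMF, −78 to −20 °C; AcOH, H2O
Reagents that add atoms: N,N-dimethylformamide, CN(C)C=O
Why: Deprotonative lithiation and formylation, in which, after O-lithiation, the amide base should remove the most acidic ring proton, H-5 of 5 between the ring oxygen and the C–Br carbon (the site selectivity known for 3-bromofuran), and DMF formylates the furyllithium, placing the future C6 next to the bromine-bearing carbon.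

Step 4
Reactants: 7 3-bromo-4-[(1R)-1-hydroxybutyl]furan-2-carbaldehyde
Product: 8 (1R)-1-(4-bromo-5-formylfuran-3-yl)butyl acetate
Conditions: Ac2O, pyridine, 4-(dimethylamino)pyridine (5 mol%), CH2Cl2, 0 °C
Reagents that add atoms: acetic anhydride, CC(=O)OC(C)=O
Why: Nucleophile-catalysed O-acylation of the secondary alcohol should give the acetate with retention, since no bond to C1′ is broken, and it is placed here because an acetate would not survive the lithiation of step 3.

Step 5
Reactants: 8 (1R)-1-(4-bromo-5-formylfuran-3-yl)butyl acetate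
Product: 9 (1R)-1-[4-bromo-5-[(E)-{2-[(4-methylphenyl)sulfonyl]hydrazinylidene}methyl]furan-3-yl]butyl acetate
Conditions: TsNHNH2 (1.05 equiv), MeOH, 20 °C
Reagents that add atoms: 4-methylbenzenesulfonohydrazide, Cc1ccc(cc1)S(=O)(=O)NN
Why: Condensation of the aldehyde with the sulfonyl hydrazide (hydrazone formation) should proceed under neutral conditions that leave the acetate and the C–Br bond untouched.

Step 6
Reactants: 9 (1R)-1-[4-bromo-5-[(E)-{2-[(4-methylphenyl)sulfonyl]hydrazinylidene}methyl]furan-3-yl]butyl acetate
Product: 12 (2E)-2-[(1R)-1-(acetyloxy)butyl]-3-bromopent-2-en-4-ynal, via tosylhydrazone sodium salt 10 (not isolated), via furyldiazomethane 11 (not isolated)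
Conditions: NaH (1.05 equiv), THF, 0 °C; then high dilution in 1,4-dioxane, 70 °C, dark, no metal catalyst
Reagents that add atoms: none
Why: Bamford–Stevens reaction followed by the known ring-opening of a 2-furylcarbene, in which the salt loses sulfinate to the diazoalkane, loss of N2 puts a carbene on the carbon attached to the furan, the ring O–C bond at that position breaks so that these two carbons become the terminal alkyne while the furan oxygen ends as the aldehyde oxygen, and the two β-carbons of the furan remain as the tetrasubstituted alkene with formyl and ethynyl cis.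

Step 7
Reactants: 12 (2E)-2-[(1R)-1-(acetyloxy)butyl]-3-bromopent-2-en-4-ynal
Product: 13 (2E)-2-[(1R)-1-(acetyloxy)butyl]-3-bromopent-2-en-4-ynoic acid
Conditions: NaClO2, NaH2PO4, 2-methyl-2-butene, t-BuOH–H2O, 0 °C
Reagents that add atoms: sodium chlorite, [Na+].[O-]Cl=O
Why: Pinnick (chlorite) oxidation of the enal to the carboxylic acid should leave the alkene geometry, the alkyne, the vinylic bromide and the acetate untouched, the alkene scavenger removing HOCl.

Step 8
Reactants: 13 (2E)-2-[(1R)-1-(acetyloxy)butyl]-3-bromopent-2-en-4-ynoic acid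
Product: 14 acetoxyfimbrolide, (1R)-1-[(5E)-4-bromo-5-(bromomethylidene)-2-oxo-2,5-dihydrofuran-3-yl]butyl acetate
Conditions: NBS (1.1 equiv), NaHCO3 (0.2 equiv), MeCN, 0 °C, dark
Reagents that add atoms: N-bromosuccinimide, O=C1CCC(=O)N1Br
Why: Bromolactonisation of an alkynoic acid: Br+ from NBS activates the terminal C5≡C6 triple bond as a bridged bromirenium ion and a carboxylate oxygen attacks C5 from the opposite face, so O1–C5 and C6–Br form in one stereospecific anti addition. The closest known reactions are the NBS or I2 cyclisations of 4-pentynoic acids and of (Z)-2-en-4-ynoic acids to (E)-5-(halomethylene)furanones. The butenolide ring closes in the 5-exo-dig mode, the cis C3=C4 double bond inherited from the furan holding C2 and C5 on the same side. No new stereocenter forms; the C5=C6 geometry is fixed by the anti addition, which places Br on C6 trans to O1 and therefore cis to C4, as in the target, and C1′ is not touched. The step needs 5-exo attack at C5 rather than 6-endo attack at C6 (to a 2-pyranone) or bromination of the acetylenic C–H; Markovnikov opening at the internal carbon of a terminal alkyne, the electron-poor tetrasubstituted C3=C4 bond being inert to Br+, and the absence of silver salts or strong base should secure this. Exclusion of light guards the product against E to Z isomerisation.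

**Compound list**
1 | 3,4-dibromofuran | Brc1cocc1Br | starting material
2 | N-methoxy-N-methylbutanamide | CCCC(=O)N(C)OC | starting material
3 | 3-bromo-4-lithiofuran | [Li]c1cocc1Br | intermediate
4 | 1-(4-bromofuran-3-yl)butan-1-one | CCCC(=O)c1cocc1Br | intermediate
5 | (1R)-1-(4-bromofuran-3-yl)butan-1-ol | CCC[C@@H](O)c1cocc1Br | intermediate
6 | lithium (1R)-1-(4-bromo-5-lithiofuran-3-yl)butan-1-olate | CCC[C@@H](O[Li])c1coc([Li])c1Br | intermediate
7 | 3-bromo-4-[(1R)-1-hydroxybutyl]furan-2-carbaldehyde | CCC[C@@H](O)c1coc(C=O)c1Br | intermediate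
8 | (1R)-1-(4-bromo-5-formylfuran-3-yl)butyl acetate | CCC[C@@H](OC(C)=O)c1coc(C=O)c1Br | intermediate
9 | (1R)-1-[4-bromo-5-[(E)-{2-[(4-methylphenyl)sulfonyl]hydrazinylidene}methyl]furan-3-yl]butyl acetate | CCC[C@@H](OC(C)=O)c1coc(/C=N/NS(=O)(=O)c2ccc(C)cc2)c1Br | intermediate
10 | sodium salt of 9 (N-sodio tosylhydrazone) | CCC[C@@H](OC(C)=O)c1coc(/C=N/[N-]S(=O)(=O)c2ccc(C)cc2)c1Br.[Na+] | intermediate
11 | (1R)-1-[4-bromo-5-(diazomethyl)furan-3-yl]butyl acetate | CCC[C@@H](OC(C)=O)c1coc(C=[N+]=[N-])c1Br | intermediate
12 | (2E)-2-[(1R)-1-(acetyloxy)butyl]-3-bromopent-2-en-4-ynal (formyl and ethynyl cis) | CCC[C@@H](OC(C)=O)/C(C=O)=C(\Br)C#C | intermediate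
13 | (2E)-2-[(1R)-1-(acetyloxy)butyl]-3-bromopent-2-en-4-ynoic acid (carboxyl and ethynyl cis) | CCC[C@@H](OC(C)=O)/C(C(=O)O)=C(\Br)C#C | intermediate
14 | acetoxyfimbrolide, (1R)-1-[(5E)-4-bromo-5-(bromomethylidene)-2-oxo-2,5-dihydrofuran-3-yl]butyl acetate | CCC[C@@H](OC(C)=O)C1=C(Br)/C(=C\Br)OC1=O | target

**Count**
Total steps: 8. Longest linear sequence: 8 (fully linear from 3,4-dibromofuran).

**Steps most likely to fail and fallbacks**

Step 6 is the riskiest. The diazoalkane may be consumed before it loses nitrogen, by dipolar cycloaddition to the electron-poor alkyne or alkene of the product or by azine formation. The sulfinate set free may also displace the vinylic bromine of the β-bromo enal, and the cis enynal may isomerise on prolonged heating. The fallback sets out from 5 and returns at 13, and opens the furan without a carbene. Compound 5 is lithiated to 6 as in step 3 and trapped with B(OMe)3 to give dimethyl {3-bromo-4-[(1R)-1-hydroxybutyl]furan-2-yl}boronate F1. Oxidation (H2O2, then Et3N) gives the butenolide 3-bromo-4-[(1R)-1-hydroxybutyl]furan-2(5H)-one F2, whose ring again locks the cis relation. Reduction with iBu2AlH (CH2Cl2, −78 °C) gives the lactol 3-bromo-4-[(1R)-1-hydroxybutyl]-2,5-dihydrofuran-2-ol F3. Seyferth–Gilbert homologation of its open aldehyde form with dimethyl (1-diazo-2-oxopropyl)phosphonate (K2CO3, MeOH) gives the ene-yne diol (2Z,3R)-2-(1-bromoprop-2-yn-1-ylidene)hexane-1,3-diol F4. Chemoselective oxidation of the primary allylic alcohol (2,2,6,6-tetramethylpiperidin-1-oxyl cat., PhI(OAc)2, MeCN–H2O) gives (2E)-3-bromo-2-[(1R)-1-hydroxybutyl]pent-2-en-4-ynoic acid F5, and acetylation (Ac2O, pyridine, aqueous work-up) gives 13.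

Step 8 is next. The alkyne is deactivated by the neighbouring vinylic bromine and the conjugated acid and may take up Br+ slowly. Closure in the 6-endo sense, bromination of the acetylenic C–H, or light- or radical-induced isomerisation of the new double bond could then compete. The fallback sets out from 13 and returns at 14, and separates ring closure from bromination. Anti oxymercuration of the alkyne with Hg(OAc)2 (CH2Cl2, 0 °C), then aq. KBr, closes the same O1–C5 bond and should give the vinylmercurial (1R)-1-[(5E)-4-bromo-5-[(bromomercurio)methylidene]-2-oxo-2,5-dihydrofuran-3-yl]butyl acetate F6. Bromodemercuration (Br2, pyridine, −40 °C, dark), which proceeds with retention at the vinylic carbon, then gives 14.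

Step 3 is third. The base may deprotonate the other α-position (H-2 of 5, next to the alkoxide-bearing substituent), or the bromine may migrate in the lithiated furan. The fallback sets out from 5 and returns at 7, and takes the alkoxide out of play. Silylation (tert-butyldimethylsilyl chloride, imidazole, DMF) gives tert-butyl[(1R)-1-(4-bromofuran-3-yl)butoxy]dimethylsilane F7, in which only the bromine directs and the bulky ether shields H-2. LiN(iPr)2 then DMF gives 3-bromo-4-[(1R)-1-{[tert-butyl(dimethyl)silyl]oxy}butyl]furan-2-carbaldehyde F8, and Bu4NF buffered with AcOH returns 7.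

**Further compounds**
F1 | step 6 | dimethyl {3-bromo-4-[(1R)-1-hydroxybutyl]furan-2-yl}boronate | CCC[C@@H](O)c1coc(B(OC)OC)c1Br
F2 | step 6 | 3-bromo-4-[(1R)-1-hydroxybutyl]furan-2(5H)-one | CCC[C@@H](O)C1=C(Br)C(=O)OC1
F3 | step 6 | 3-bromo-4-[(1R)-1-hydroxybutyl]-2,5-dihydrofuran-2-ol | CCC[C@@H](O)C1=C(Br)C(O)OC1
F4 | step 6 | (2Z,3R)-2-(1-bromoprop-2-yn-1-ylidene)hexane-1,3-diol | CCC[C@@H](O)/C(CO)=C(\Br)C#C
F5 | step 6 | (2E)-3-bromo-2-[(1R)-1-hydroxybutyl]pent-2-en-4-ynoic acid | CCC[C@@H](O)/C(C(=O)O)=C(\Br)C#C
F6 | step 8 | (1R)-1-[(5E)-4-bromo-5-[(bromomercurio)methylidene]-2-oxo-2,5-dihydrofuran-3-yl]butyl acetate | CCC[C@@H](OC(C)=O)C1=C(Br)/C(=C\[Hg]Br)OC1=O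
F7 | step 3 | tert-butyl[(1R)-1-(4-bromofuran-3-yl)butoxy]dimethylsilane | CCC[C@@H](O[Si](C)(C)C(C)(C)C)c1cocc1Br
F8 | step 3 | 3-bromo-4-[(1R)-1-{[tert-butyl(dimethyl)silyl]oxy}butyl]furan-2-carbaldehyde | CCC[C@@H](O[Si](C)(C)C(C)(C)C)c1coc(C=O)c1Br
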